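**Plan**

1. Labels: ring A is a1(CMe2)–a2(CHBr)–a3(CH2)–a4(CHOH)–a5(CMe); ring B is b1(C–OH, bonded to a5)–b2–b3–b4(CMe)–b5(C–OH)–b6; ring C is b4–c1(CHBr)–c2–c3–c4(CMeOH)–b5. In ring B the carbinol b1 is para to the methylated fusion carbon b4, and the functionalised c1 and c4 flank the b4–b5 fusion: the imprint of a 2-substituted butadiene added across the methyl-bearing C=C of a 2,5-disubstituted p-benzoquinone.
2. Retrosynthesis: C–Br at c1, O at b1 (back to b1=b2), CH3–c4 and O–b5 are removed first. Then b5–b6 and b3–b4 are cut together (retro-Diels–Alder) to the 2-(ring A)buta-1,3-diene 13 and 2-methoxy-5-methyl-1,4-benzoquinone 15. Diene 13 is cut at its two methylene carbons and at a2–Br back to a cyclopentenylacetaldehyde, the C4–C5 seco form of 5-oxobornyl acetate.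
3. Forward: ring A is carved out of (+)-borneol and carried as a bromo diene; ring C enters preformed as the quinone; ring B closes in the cycloaddition. Ring C is then adjusted (b5–OH, c4–CH3, carbonyl transposition, c1–Br) and b1=b2 is hydrated last.
4. Stereochemistry: a4 and a5 come from borneol; a2 from a trans epoxide, directed hydride opening and SN2 inversion; b4 from the chiral boron catalyst. b5–OH, c4, c1 and b1 are all relayed from the b4 methyl.

Key step: step 13

Conventions: on ring A, α is the face carrying the a5 side chain and the a4 oxygen, β the face of the a5 methyl; on the decalin, β is the face of the b4 methyl. RA = (1R,3R,5S)-3-bromo-5-[(tert-butyldimethylsilyl)oxy]-1,2,2-trimethylcyclopentyl (ring A attached through a5, with a2-Br and a4-OTBS both α). The acetal carbon in 8–10 and c1 in 20 are temporary stereocentres carried as mixtures.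

Assumption: the (R)-configured oxazaborolidinium catalyst is taken to be the hand that leaves open the quinone face leading to the (4aS,8aR) adduct 16; if the induction runs the other way, the (S)-catalyst is used and nothing else changes.

**Route**

Step 1
Reactants: 1 (+)-borneol
Product: 2 (+)-bornyl acetate
Conditions: Ac2O, pyridine, DMAP (cat.), CH2Cl2, rt
Reagents that add atoms: acetic anhydride, CC(=O)OC(C)=O
Why: DMAP-catalysed acylation of the secondary alcohol gives the ester that the chromium oxidation of the next step requires and touches no stereocentre.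

Step 2
Reactants: 2 (+)-bornyl acetate
Product: 3 5-oxobornyl acetate
Conditions: CrO3, AcOH/Ac2O, 80 °C
Reagents that add atoms: chromium trioxide, O=[Cr](=O)=O
Why: Remote methylene oxidation of bornyl esters by hexavalent chromium is a classical reaction that goes to C5, the ring CH2 farthest from the deactivating acetoxy group, so the ketone marks the C4–C5 bond to be cut without touching the stereocentres.

Step 3
Reactants: 3 5-oxobornyl acetate
Product: 4 acetoxy cyclopentenyl acetaldehyde
Conditions: hν (medium-pressure Hg lamp, Pyrex), degassed pentane, rt, partial conversion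
Reagents that add atoms: none
Why: Norrish type 1 α-cleavage of the bicyclo[2.2.1]heptanone on its more substituted (C4) side, followed by hydrogen transfer from C3 to the acyl radical, should open the bicycle to the cyclopent-3-enyl acetaldehyde, as camphor gives campholenic aldehyde, with a4 and a5 untouched.

Step 4
Reactants: 4 acetoxy cyclopentenyl acetaldehyde
Product: 5 acetoxy dimethyl acetal
Conditions: HC(OMe)3, MeOH, PPTS (cat.), rt
Reagents that add atoms: trimethyl orthoformate, COC(OC)OC
Why: Acid-catalysed acetalisation with orthoformate masks the aldehyde against peracid and hydride, while the mild pyridinium acid leaves the allylic acetate in place.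

Step 5
Reactants: 5 acetoxy dimethyl acetal
Product: 6 β-epoxy acetate
Conditions: mCPBA, NaHCO3, CH2Cl2, 0 °C
Reagents that add atoms: 3-chloroperbenzoic acid, OOC(=O)c1cccc(Cl)c1
Why: Prilezhaev epoxidation of the cis-disubstituted alkene, with the peracid approaching anti to the allylic acetoxy group and the a5 side chain, should place the oxirane on the β face (new centres a2 and a3).

Step 6
Reactants: 6 β-epoxy acetate
Product: 8 cyclic methyl acetal alcohol (a2-OH β), via trans-1,3-diol 7 (not isolated)
Conditions: NaAlH2(OCH2CH2OMe)2, THF, 0 °C → rt; aq. NaOH work-up; then PPTS (cat.), CH2Cl2, rt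
Reagents that add atoms: none
Why: The hydride first cleaves the acetate and the a4 alkoxyaluminate then delivers hydride intramolecularly to the adjacent oxirane carbon a3 (the epoxy alcohol to 1,3-diol opening, a2 being neopentyl besides), which leaves the β C–O bond at a2 intact, and acid then closes the five-membered mixed acetal from the a4 hydroxyl, the only one cis to the side chain, so that the a2 alcohol alone stays free.

Step 7
Reactants: 8 cyclic methyl acetal alcohol
Product: 9 cyclic methyl acetal bromide (a2-Br α)
Conditions: CBr4, PPh3, CH2Cl2, 0 °C → reflux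
Reagents that add atoms: carbon tetrabromide, BrC(Br)(Br)Br
Why: Appel reaction, in which bromide displaces the alkoxyphosphonium group in an SN2 step with inversion and so moves the a2 substituent from β to α, cis to the a4 oxygen as in the target.

Step 8
Reactants: 9 cyclic methyl acetal bromide
Product: 10 bromo lactol
Conditions: 1 M HCl, THF, rt
Reagents that add atoms: water, O
Why: Mild aqueous acid hydrolyses the mixed acetal to the lactol, the masked hydroxy aldehyde, without affecting the secondary bromide.

Step 9
Reactants: 10 bromo lactol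
Product: 11 hydroxy enal (2-substituted acrolein)
Conditions: aq. CH2O (37%), pyrrolidine (10 mol %), EtCO2H (10 mol %), iPrOH, 45 °C
Reagents that add atoms: formaldehyde, C=O
Why: Amine-catalysed Mannich condensation with formaldehyde followed by elimination (the α-methylenation of aldehydes) acts on the open hydroxy aldehyde form at its only enolisable carbon and creates b6 on the carbon that becomes b1.

Step 10
Reactants: 11 hydroxy enal
Product: 12 dienol
Conditions: Ph3PCH3Br, KN(SiMe3)2 (3 equiv of ylide), THF, 0 °C → rt
Reagents that add atoms: methyltriphenylphosphonium bromide, C[P+](c1ccccc1)(c1ccccc1)c1ccccc1.[Br-]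
Why: Wittig methylenation of the 2-substituted acrolein (1,2-addition of the unstabilised ylide) gives the 2-substituted buta-1,3-diene, the excess ylide serving to deprotonate the hydroxyl.

Step 11
Reactants: 12 dienol
Product: 13 silyl diene
Conditions: TBSOTf, 2,6-lutidine, CH2Cl2, −78 → 0 °C
Reagents that add atoms: tert-butyldimethylsilyl triflate, CC(C)(C)[Si](C)(C)OS(=O)(=O)C(F)(F)F
Why: A silyl triflate with a hindered pyridine base silylates the hindered secondary alcohol at low temperature, giving an ether that withstands the Lewis acid, organometallic, hydride and basic peroxide steps ahead.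

Step 12
Reactants: 14 2-methoxy-5-methylphenol
Product: 15 2-methoxy-5-methyl-1,4-benzoquinone
Conditions: (KSO3)2NO (2.2 equiv), KH2PO4 (aq), acetone/H2O, rt
Reagents that add atoms: potassium nitrosodisulfonate, [K+].[K+].[O-]S(=O)(=O)N([O])S(=O)(=O)[O-]
Why: Teuber oxidation of a phenol with a free para position by the nitrosodisulfonate radical gives the p-quinone directly.

Step 13
Reactants: 13 silyl diene; 15 2-methoxy-5-methyl-1,4-benzoquinone
Product: 16 cis-fused enedione adduct
Conditions: (R)-1-(2-methylphenyl)-3,3-diphenyltetrahydro-1H,3H-pyrrolo[1,2-c][1,3,2]oxazaborole·HNTf2 (20 mol %), CH2Cl2, −78 → −40 °C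
Reagents that add atoms: none
Why: The boron Lewis acid binds end-on to the more basic, methoxy-conjugated carbonyl (future c1) and the s-cis diene then adds in a concerted, asynchronous [4+2] cycloaddition, suprafacial on both partners, to the methyl-bearing C=C of the quinone; the closest known reaction type is the oxazaborolidinium- or BF3-promoted Diels–Alder reaction of this quinone with simple 2-substituted dienes. Ring B closes as a cyclohexene in this single [4+2] event, b3–b4 and b5–b6 being formed together. The cis relationship of b4–CH3 and b5–H follows from suprafacial addition to the dienophile, and the absolute configuration at b4 is set by the catalyst, which shields one face of the bound quinone, the ring-A centres being too remote to compete. Site selectivity is secured by the methoxy group, which donates into its own double bond and leaves the methylated one as the dienophile. Regioselectivity (b6 to b5, ring A para to b4) is secured by monodentate coordination at the c1 carbonyl, which makes b5 the electrophilic β-carbon that pairs with the larger-coefficient terminus b6 of the 2-alkyl diene, whereas a chelating Lewis acid on the other carbonyl and the methoxy oxygen would reverse it and is avoided. b5 needs no control beyond the cis fusion because it is re-set in step 14.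

Step 14
Reactants: 16 cis-fused enedione adduct
Product: 18 trans-fused α-ketol (b5-OH α), via potassium enolate 17 (not isolated)
Conditions: KN(SiMe3)2, THF, −78 °C; then 2-(phenylsulfonyl)-3-phenyloxaziridine, −78 °C; aq. NH4Cl
Reagents that add atoms: 2-(phenylsulfonyl)-3-phenyloxaziridine, O=S(=O)(c1ccccc1)N1OC1c1ccccc1
Why: The ring-fusion hydrogen at b5 is the only enolisable position (b4 is quaternary, so aromatisation is blocked), and the oxaziridine transfers oxygen to the planar enolate on the face opposite the adjacent angular methyl (electrophilic enolate hydroxylation), which sets b5–OH α and makes the ring fusion trans.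

Step 15
Reactants: 18 trans-fused α-ketol
Product: 19 c4 methyl carbinol
Conditions: MeMgBr (3 equiv), THF, −78 → −40 °C; aq. NH4Cl
Reagents that add atoms: methylmagnesium bromide, C[Mg]Br
Why: Grignard 1,2-addition occurs at the c4 ketone only, because the c1 carbonyl is a deactivated vinylogous ester, and the reagent enters from the α face since the β face is blocked by the 1,3-related axial b4 methyl (as with 6-oxo steroids under an angular methyl), giving c4–OH β trans-diaxial to b5–OH.

Step 16
Reactants: 19 c4 methyl carbinol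
Product: 21 transposed enone, via allylic alcohol 20 (not isolated)
Conditions: iBu2AlH (5 equiv), CH2Cl2, −78 °C; then 1 M HCl, THF, 0 °C
Reagents that add atoms: water, O
Why: Stork–Danheiser sequence, in which 1,2-reduction of the vinylogous ester carbonyl and acid-promoted loss of the c1 hydroxyl through the methoxy-stabilised allyl cation, with hydrolysis to the c3 ketone, give the transposed enone, the tertiary carbinols not being ionised under these mild conditions.

Step 17
Reactants: 21 transposed enone
Product: 22 α-epoxy ketone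
Conditions: 30% H2O2, NaOH (aq, cat.), MeOH, 0 °C
Reagents that add atoms: hydrogen peroxide, OO
Why: Weitz–Scheffer nucleophilic epoxidation, in which hydroperoxide adds to c1 axially from the face away from the neighbouring b4 methyl and so places the oxirane on the α face (new centres c1 and c2), while the isolated b1=b2 alkene is inert.

Step 18
Reactants: 22 α-epoxy ketone
Product: 24 allylic alcohol (c1-OH α), via epoxy hydrazone 23 (not isolated)
Conditions: N2H4·H2O, AcOH (cat.), MeOH, 0 °C → rt
Reagents that add atoms: none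
Why: Wharton transposition, in which the hydrazone opens the oxirane to a vinyl diazene that loses N2, leaving the c1 oxygen where the epoxide put it (α, axial), removing the c3 oxygen and placing the alkene at c2=c3.

Step 19
Reactants: 24 allylic alcohol
Product: 25 saturated triol
Conditions: 2-nitrobenzenesulfonylhydrazide, Et3N, CH2Cl2, rt
Reagents that add atoms: none
Why: Diimide transfers two hydrogens to the unhindered cis-disubstituted c2=c3 alkene and leaves the trisubstituted, quaternary-flanked b1=b2 alkene and the C–Br bond alone (no new stereocentre).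

Step 20
Reactants: 25 saturated triol
Product: 26 c1 bromide (equatorial, β)
Conditions: CBr4, PPh3, toluene, 0 → 60 °C
Reagents that add atoms: carbon tetrabromide, BrC(Br)(Br)Br
Why: Appel reaction on the axial c1 alcohol, bromide displacing the alkoxyphosphonium group with inversion to the equatorial β bromide, while the tertiary alcohols do not react.

Step 21
Reactants: 26 c1 bromide
Product: 28 a4-O-silyl neoirietetraol, via tertiary hydroperoxide 27 (not isolated)
Conditions: Co(acac)2 (20 mol %), PhSiH3, O2 (1 atm), iPrOH/CH2Cl2, rt; then PPh3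
Reagents that add atoms: dioxygen, O=O
Why: Mukaiyama hydration, in which hydrogen-atom transfer from a cobalt hydride to b2 gives the tertiary b1 radical that is trapped by O2 axially, because the very large ring-A substituent must stay equatorial on the trans-decalin chair, so that reduction of the hydroperoxide leaves b1–OH α (axial), syn to b5–OH.

Step 22
Reactants: 28 a4-O-silyl neoirietetraol
Product: 29 neoirietetraol
Conditions: HF (48% aq.), MeCN, rt
Reagents that add atoms: none
Why: Fluoride-mediated cleavage of the silyl ether under mildly acidic conditions frees the a4 hydroxyl without ionising the tertiary alcohols or eliminating the secondary bromides.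

**Compound list**

1 | (+)-borneol, (1R,2S,4R)-1,7,7-trimethylbicyclo[2.2.1]heptan-2-ol | CC1(C)[C@H]2C[C@H](O)[C@]1(C)CC2 | starting material
2 | (+)-bornyl acetate, (1R,2S,4R)-1,7,7-trimethylbicyclo[2.2.1]hept-2-yl acetate | CC1(C)[C@H]2C[C@H](OC(C)=O)[C@]1(C)CC2 | intermediate
3 | 5-oxobornyl acetate, (1R,2S,4R)-1,7,7-trimethyl-5-oxobicyclo[2.2.1]hept-2-yl acetate | CC1(C)[C@H]2C[C@H](OC(C)=O)[C@]1(C)CC2=O | intermediate
4 | 2-[(1R,5S)-5-acetoxy-1,2,2-trimethylcyclopent-3-en-1-yl]acetaldehyde (alkene a2=a3, a4-OAc α) | CC1(C)C=C[C@H](OC(C)=O)[C@]1(C)CC=O | intermediate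
5 | (1S,5R)-5-(2,2-dimethoxyethyl)-4,4,5-trimethylcyclopent-2-en-1-yl acetate | CC1(C)C=C[C@H](OC(C)=O)[C@]1(C)CC(OC)OC | intermediate
6 | β-epoxide of 5: a2,a3-oxirane trans to the a4 acetoxy group and the acetal side chain | CC1(C)[C@H]2O[C@H]2[C@H](OC(C)=O)[C@]1(C)CC(OC)OC | intermediate
7 | 5-(2,2-dimethoxyethyl)-4,4,5-trimethylcyclopentane-1,3-diol with a2-OH β and a4-OH α (trans diol, a4-OH cis to the side chain) | CC1(C)[C@@H](O)C[C@H](O)[C@]1(C)CC(OC)OC | intermediate (not isolated)
8 | cis-fused 2-methoxy-3a,4,4-trimethylhexahydro-2H-cyclopenta[b]furan-5-ol, 5-OH (a2) on the convex β face, anomeric mixture | CC1(C)[C@@H](O)C[C@H](OC2OC)[C@]1(C)C2 | intermediate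
9 | cis-fused 5-bromo-2-methoxy-3a,4,4-trimethylhexahydro-2H-cyclopenta[b]furan, bromine (a2) on the concave α face, anomeric mixture | CC1(C)[C@H](Br)C[C@H](OC2OC)[C@]1(C)C2 | intermediate
10 | cis-fused 5-bromo-3a,4,4-trimethylhexahydro-2H-cyclopenta[b]furan-2-ol (lactol of the hydroxy aldehyde), anomeric mixture | CC1(C)[C@H](Br)C[C@H](OC2O)[C@]1(C)C2 | intermediate
11 | 2-[(1R,3R,5S)-3-bromo-5-hydroxy-1,2,2-trimethylcyclopentyl]prop-2-enal, in equilibrium with its lactol | CC1(C)[C@H](Br)C[C@H](O)[C@]1(C)C(=C)C=O | intermediate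
12 | (1S,2R,4R)-4-bromo-2-(buta-1,3-dien-2-yl)-2,3,3-trimethylcyclopentan-1-ol | CC1(C)[C@H](Br)C[C@H](O)[C@]1(C)C(=C)C=C | intermediate
13 | tert-butyl{[(1S,2R,4R)-4-bromo-2-(buta-1,3-dien-2-yl)-2,3,3-trimethylcyclopentyl]oxy}dimethylsilane | CC1(C)[C@H](Br)C[C@H](O[Si](C)(C)C(C)(C)C)[C@]1(C)C(=C)C=C | intermediate
14 | 2-methoxy-5-methylphenol | COc1ccc(C)cc1O | starting material
15 | 2-methoxy-5-methyl-1,4-benzoquinone | COC1=CC(=O)C(C)=CC1=O | intermediate
16 | (4aS,8aR)-2-methoxy-4a-methyl-7-RA-4a,5,8,8a-tetrahydronaphthalene-1,4-dione (cis-fused; b4-CH3 and b5-H both β; alkene b1=b2) | CC1(C)[C@H](Br)C[C@H](O[Si](C)(C)C(C)(C)C)[C@]1(C)C1=CC[C@]2(C)C(=O)C=C(OC)C(=O)[C@@H]2C1 | intermediate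
17 | potassium enolate of 16 (c4 enolate, b5=c4) | CC1(C)[C@H](Br)C[C@H](O[Si](C)(C)C(C)(C)C)[C@]1(C)C1=CC[C@]2(C)C(=O)C=C(OC)C([O-])=C2C1.[K+] | intermediate (not isolated)
18 | (4aS,8aR)-8a-hydroxy-2-methoxy-4a-methyl-7-RA-4a,5,8,8a-tetrahydronaphthalene-1,4-dione (trans-fused; b5-OH α, b4-CH3 β) | CC1(C)[C@H](Br)C[C@H](O[Si](C)(C)C(C)(C)C)[C@]1(C)C1=CC[C@]2(C)C(=O)C=C(OC)C(=O)[C@@]2(O)C1 | intermediate
19 | trans-decalin vinylogous ester: c1 C=O, c2=c3(OMe), c4 with β-OH and α-CH3, b5-OH α, b4-CH3 β, b1=b2, RA on b1 | CC1(C)[C@H](Br)C[C@H](O[Si](C)(C)C(C)(C)C)[C@]1(C)C1=CC[C@]2(C)C(=O)C=C(OC)[C@@](C)(O)[C@@]2(O)C1 | intermediate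
20 | c1 allylic alcohol of 19 (c1-OH, c2=c3(OMe) enol ether; c1 epimers) | CC1(C)[C@H](Br)C[C@H](O[Si](C)(C)C(C)(C)C)[C@]1(C)C1=CC[C@]2(C)C(O)C=C(OC)[C@@](C)(O)[C@@]2(O)C1 | intermediate (not isolated)
21 | transposed enone: c1=c2, c3 C=O, c4 with β-OH and α-CH3, b5-OH α, b4-CH3 β, b1=b2, RA on b1 | CC1(C)[C@H](Br)C[C@H](O[Si](C)(C)C(C)(C)C)[C@]1(C)C1=CC[C@]2(C)C=CC(=O)[C@@](C)(O)[C@@]2(O)C1 | intermediate
22 | c1,c2-α-epoxide of 21 (oxirane trans to the b4 methyl), c3 ketone | CC1(C)[C@H](Br)C[C@H](O[Si](C)(C)C(C)(C)C)[C@]1(C)C1=CC[C@]2(C)[C@@H]3O[C@@H]3C(=O)[C@@](C)(O)[C@@]2(O)C1 | intermediate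
23 | c3 hydrazone of 22 | CC1(C)[C@H](Br)C[C@H](O[Si](C)(C)C(C)(C)C)[C@]1(C)C1=CC[C@]2(C)[C@@H]3O[C@@H]3C(=NN)[C@@](C)(O)[C@@]2(O)C1 | intermediate (not isolated)
24 | allylic alcohol: c1-OH α (axial), c2=c3, c4 with β-OH and α-CH3, b5-OH α, b1=b2, RA on b1 | CC1(C)[C@H](Br)C[C@H](O[Si](C)(C)C(C)(C)C)[C@]1(C)C1=CC[C@]2(C)[C@H](O)C=C[C@@](C)(O)[C@@]2(O)C1 | intermediate
25 | saturated triol: as 24 with c2–c3 single bond | CC1(C)[C@H](Br)C[C@H](O[Si](C)(C)C(C)(C)C)[C@]1(C)C1=CC[C@]2(C)[C@H](O)CC[C@@](C)(O)[C@@]2(O)C1 | intermediate
26 | dibromo diol: c1-Br β (equatorial), c4 with β-OH and α-CH3, b5-OH α, b1=b2, RA on b1 | CC1(C)[C@H](Br)C[C@H](O[Si](C)(C)C(C)(C)C)[C@]1(C)C1=CC[C@]2(C)[C@@H](Br)CC[C@@](C)(O)[C@@]2(O)C1 | intermediate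
27 | b1 tertiary hydroperoxide of 28 (b1-OOH α, RA β) | CC1(C)[C@H](Br)C[C@H](O[Si](C)(C)C(C)(C)C)[C@]1(C)[C@@]1(OO)CC[C@]2(C)[C@@H](Br)CC[C@@](C)(O)[C@@]2(O)C1 | intermediate (not isolated)
28 | a4-O-tert-butyldimethylsilyl neoirietetraol (b1-OH α axial, RA β equatorial) | CC1(C)[C@H](Br)C[C@H](O[Si](C)(C)C(C)(C)C)[C@]1(C)[C@@]1(O)CC[C@]2(C)[C@@H](Br)CC[C@@](C)(O)[C@@]2(O)C1 | intermediate
29 | neoirietetraol | CC1(C)[C@H](Br)C[C@H](O)[C@]1(C)[C@@]1(O)CC[C@]2(C)[C@@H](Br)CC[C@@](C)(O)[C@@]2(O)C1 | target

**Step count and risks**

Total: 22 steps. Longest linear sequence: 21 steps (steps 1–11 and 13–22); step 12 is a one-step side branch.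

Most likely to fail:

Step 20. The axial alkoxyphosphonium ion at c1 has an anti-periplanar hydrogen at c2, so elimination to the c1=c2 alkene may outrun the backside entry of bromide, which has to pass the axial b4 methyl. The fallback sets out from 25 and puts the hydrogen, not the bromine, in last. The b1=b2 alkene is hydrated first under the conditions of step 21, through the hydroperoxide F4, to the tetraol F5. Its only secondary hydroxyl is oxidised with Dess–Martin periodinane to the c1 ketone F6, which is condensed with N2H4·H2O to the hydrazone F7. Oxidation of F7 with N-bromosuccinimide/pyridine gives the vinyl bromide F8 (c1-Br, c1=c2). Hydrogen-atom-transfer hydrogenation [Mn(dpm)3 (dpm = 2,2,6,6-tetramethylheptane-3,5-dionate), PhSiH3, tBuOOH, iPrOH] should then deliver hydrogen to c1 axially, from the face away from the b4 methyl, leaving the equatorial bromide. The route is rejoined at 28.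

Step 7. Bromide must enter on the concave face next to the quaternary a1, so anti elimination to the cyclopentene or a 1,2-methyl shift from a1 may compete with substitution. The fallback sets out from 8 and again sets a2 by hydrogen delivery to the open face. Oxidation with Dess–Martin periodinane gives the cyclopentanone F2. Treatment with (PhO)3P/Br2/Et3N converts it into the vinyl bromide F3 (a2-Br, a2=a3). Syn hydrogenation over Rh/Al2O3 (H2, EtOAc) from the convex β face of the cis-fused bicycle should leave the bromine α. The route is rejoined at 9.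

Step 13. The catalyst may discriminate the quinone faces poorly at a double bond remote from its binding site, giving both cis adducts, or the strong acid may oligomerise the hindered diene. The fallback sets out from 13 and 15 and gives up reagent control of the b4 configuration. BF3·OEt2 (monodentate, so the same regiochemistry) in CH2Cl2 at −78 °C should give both cis adducts. Because ring A is enantiopure these are diastereomers, and 16 is separated by chromatography from its (4aR,8aS) diastereomer F1. The route is rejoined at 16.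

Further compounds
F1 | step 13 | (4aR,8aS) diastereomer of 16 (cis-fused, b4-CH3 and b5-H both α) | CC1(C)[C@H](Br)C[C@H](O[Si](C)(C)C(C)(C)C)[C@]1(C)C1=CC[C@@]2(C)C(=O)C=C(OC)C(=O)[C@H]2C1
F2 | step 7 | cis-fused 2-methoxy-3a,4,4-trimethylhexahydro-5H-cyclopenta[b]furan-5-one (a2 ketone) | CC1(C)C(=O)C[C@H](OC2OC)[C@]1(C)C2
F3 | step 7 | cis-fused 5-bromo-2-methoxy-3a,4,4-trimethyl-3,3a,4,6a-tetrahydro-2H-cyclopenta[b]furan (a2 vinyl bromide) | CC1(C)C(Br)=C[C@H](OC2OC)[C@]1(C)C2
F4 | step 20 | b1 hydroperoxide of F5 (b1-OOH α, c1-OH α) | CC1(C)[C@H](Br)C[C@H](O[Si](C)(C)C(C)(C)C)[C@]1(C)[C@@]1(OO)CC[C@]2(C)[C@H](O)CC[C@@](C)(O)[C@@]2(O)C1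
F5 | step 20 | tetraol: 28 with c1-OH α in place of c1-Br | CC1(C)[C@H](Br)C[C@H](O[Si](C)(C)C(C)(C)C)[C@]1(C)[C@@]1(O)CC[C@]2(C)[C@H](O)CC[C@@](C)(O)[C@@]2(O)C1
F6 | step 20 | c1 ketone of F5 | CC1(C)[C@H](Br)C[C@H](O[Si](C)(C)C(C)(C)C)[C@]1(C)[C@@]1(O)CC[C@]2(C)C(=O)CC[C@@](C)(O)[C@@]2(O)C1
F7 | step 20 | c1 hydrazone of F6 | CC1(C)[C@H](Br)C[C@H](O[Si](C)(C)C(C)(C)C)[C@]1(C)[C@@]1(O)CC[C@]2(C)C(=NN)CC[C@@](C)(O)[C@@]2(O)C1
F8 | step 20 | c1 vinyl bromide (c1-Br, c1=c2) | CC1(C)[C@H](Br)C[C@H](O[Si](C)(C)C(C)(C)C)[C@]1(C)[C@@]1(O)CC[C@]2(C)C(Br)=CC[C@@](C)(O)[C@@]2(O)C1
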